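A direct plan would make a protected 2,3-trans flavan-3-ol A1 (for example by enlarging a 2-aryl-2,3-dihydrobenzofuran-3-ylmethyl sulfonate through a phenonium ion) and use it twice.
One part would become the C4 electrophile A2 (4-benzylsulfanyl); the other, after inversion of C3 and benzylic oxidation at C4, the lower-unit bis(benzyl carbonate) A3.
Silver-promoted Friedel–Crafts alkylation would join them to dimer A4, whose upper C3 would then be inverted through ketone A5 and a bulky hydride, before hydrogenolysis.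
First weakness, the Friedel–Crafts union of two flavans: C6′ and C5′ of the 7,8-dioxygenated nucleophile are both activated and the cation can alkylate its own kind, so regiochemistry would be left to chance on the most valuable material.
Second weakness, the late oxidation–reduction at C3 of the dimer: ketone A5 has doubly activated α-hydrogens at C2 and C4, a basic hydride could enolise it and scramble the centres just set, and the all-cis triad would rest on this one hindered reduction.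
Third weakness, the phenonium ring enlargement: it lacks close precedent, competes with direct substitution and elimination, and about seven steps would lead only to a monomer with the wrong (trans) C2/C3 relation, corrected twice by oxidation–reduction.
In addition, the final hydrogenolysis would expose a benzylic carbonate at C4′ to C–O cleavage.

Plan of the new route (rings A/B/C = benzo, catechol and pyran ring of the upper unit; D/E/F = the same of the lower unit, primed atoms):
Retrosynthesis: ring F is opened at O1′–C2′ (cis-oxirane of a (Z)-allylic alcohol) and C3′–C4′ is cut (alkyne + aldehyde); ring C is cut across O1–C2 and C3–C4 (ortho-quinone methide + (Z)-enol benzoate); last, C4–C6′ is cut (aryllithium + salicylaldehyde).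
Forward, the interflavan bond C4–C6′ is made first, between two simple arenes that both come from 2,3,4-trihydroxybenzaldehyde, at a carbon marked by bromine; ring C then arises in one cycloaddition with C2, C3 and C4 all-cis; ring F comes last, C4′ set by catalysis and C3′, C2′ relayed from it.
The feature that allows the key step: C4 is a diarylmethine carbon and ring A carries O1 ortho to it (at C8a), so O1–C8a–C4a–C4 is a latent 1-oxadiene, while C2–C3 with cis aryl and oxygen is a latent (Z)-enol ester; both Z-alkenes come from one arylacetylene.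
The weak steps do not arise: no flavan is a Friedel–Crafts partner (the site is fixed by a C–Br bond), no hydroxyl is inverted through a ketone, no ring is enlarged, and C4′ is a free alcohol at the hydrogenolysis.

Key step: step 7

Assumption: the sense of induction of the ProPhenol–zinc catalyst in step 8 is taken as written; should it be opposite, the mirror-image catalyst would be used.

Step 1
Reactants: 1 2,3,4-trihydroxybenzaldehyde
Product: 2 3,4-bis(benzyloxy)-2-hydroxybenzaldehyde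
Conditions: BnBr (2.1 equiv), K2CO3 (2.2 equiv), DMF, rt
Reagents that add atoms: benzyl bromide, BrCc1ccccc1
Why: Williamson etherification should alkylate O3 and O4 only, the 2-hydroxyl being held in a hydrogen bond to the formyl group; 2 serves both as ring A and as the precursor of ring D.

Step 2
Reactants: 2 3,4-bis(benzyloxy)-2-hydroxybenzaldehyde
Product: 3 3,4-bis(benzyloxy)-5-bromo-2-hydroxybenzaldehyde
Conditions: NBS (1.05 equiv), MeCN, 0 °C
Reagents that add atoms: N-bromosuccinimide, O=C1CCC(=O)N1Br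
Why: Electrophilic aromatic bromination should go para to the free hydroxyl (C5, the future C6′), so that the site of the interflavan bond is fixed by a carbon–bromine bond and not by the selectivity of a later coupling.

Step 3
Reactants: 3 3,4-bis(benzyloxy)-5-bromo-2-hydroxybenzaldehyde
Product: 4 3,4-bis(benzyloxy)-5-bromo-2-(triisopropylsilyloxy)benzaldehyde
Conditions: TIPSOTf (1.2 equiv), 2,6-lutidine, CH2Cl2, 0 °C to rt
Reagents that add atoms: triisopropylsilyl trifluoromethanesulfonate, CC(C)[Si](C(C)C)(C(C)C)OS(=O)(=O)C(F)(F)F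
Why: Silylation of the phenol (the future O1′) with the bulky triisopropylsilyl group, which tolerates aryllithium, Brønsted acid and organozinc reagents, migrates only slowly to a neighbouring alkoxide and is removed later by fluoride without acid.

Step 4
Reactants: 5 3,4-bis(benzyloxy)benzaldehyde
Product: 6 1,2-bis(benzyloxy)-4-ethynylbenzene
Conditions: dimethyl (1-diazo-2-oxopropyl)phosphonate (1.3 equiv), K2CO3, MeOH, rt
Reagents that add atoms: dimethyl (1-diazo-2-oxopropyl)phosphonate, CC(=O)C(=[N+]=[N-])P(=O)(OC)OC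
Why: Seyferth–Gilbert homologation with the Ohira–Bestmann reagent turns the aldehyde into the terminal alkyne, which supplies C2/C3 of the upper unit (by way of 7) and C2′/C3′ of the lower unit.

Step 5
Reactants: 6 1,2-bis(benzyloxy)-4-ethynylbenzene
Product: 7 (Z)-2-[3,4-bis(benzyloxy)phenyl]ethenyl benzoate
Conditions: PhCO2H (1.2 equiv), [RuCl2(p-cymene)]2 (1 mol %), P(4-ClC6H4)3 (3 mol %), DMAP (4 mol %), toluene, 60 °C
Reagents that add atoms: benzoic acid, O=C(O)c1ccccc1
Why: Ruthenium-catalysed anti-Markovnikov addition of the carboxylic acid to the terminal alkyne (through a ruthenium vinylidene) should give the (Z)-enol ester, in which the aryl group and the oxygen are cis as they must be at C2 and C3.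

Step 6
Reactants: 4 3,4-bis(benzyloxy)-5-bromo-2-(triisopropylsilyloxy)benzaldehyde; 2 3,4-bis(benzyloxy)-2-hydroxybenzaldehyde
Product: 11 3,4-bis(benzyloxy)-5-{[3,4-bis(benzyloxy)-2-hydroxyphenyl](hydroxy)methyl}-2-(triisopropylsilyloxy)benzaldehyde (both carbinol epimers), via lithium α-amino alkoxide 8 (not isolated), via aryllithium 9 (not isolated), via sodium phenolate 10 (not isolated)
Conditions: LiN(Me)CH2CH2NMe2 (1.1 equiv, from the amine and n-BuLi), 4, THF, −20 °C; n-BuLi (1.1 equiv), −78 °C; then 10 (from 2 and NaH, THF, 0 °C), −78 to −20 °C; then H2O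
Reagents that add atoms: none
Why: Masking of the formyl group of 4 as its lithium α-amino alkoxide allows bromine–lithium exchange, and 1,2-addition of the aryllithium to the formyl group of phenolate 10 forms the C4–C6′ bond; water returns the aldehyde, and the carbinol carbon (both epimers) becomes trigonal in step 7.

Step 7
Reactants: 11 3,4-bis(benzyloxy)-5-{[3,4-bis(benzyloxy)-2-hydroxyphenyl](hydroxy)methyl}-2-(triisopropylsilyloxy)benzaldehyde; 7 (Z)-2-[3,4-bis(benzyloxy)phenyl]ethenyl benzoate (1.5 equiv)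
Product: 13 (2R,3R)-all-cis-7,8-bis(benzyloxy)-2-[3,4-bis(benzyloxy)phenyl]-4-[2,3-bis(benzyloxy)-5-formyl-4-(triisopropylsilyloxy)phenyl]chroman-3-yl benzoate, via ortho-quinone methide 12 (not isolated)
Conditions: 3,3′-bis(2,4,6-triisopropylphenyl)-1,1′-binaphthyl-2,2′-diyl N-triflylphosphoramide (10 mol %, the antipode that furnishes (2R,3R)-13), CHCl3, 5 Å MS, −20 °C to rt
Reagents that add atoms: none
Why: Proposed new method: the acid dehydrates benzhydrol 11 to the (E)-ortho-quinone methide 12, held as a hydrogen-bonded ion pair by the chiral phosphoramide, and the (Z)-enol benzoate 7 adds to it in an asynchronous inverse-demand oxa-[4+2] cycloaddition in which C3–C4 bond formation runs ahead of O1–C2 closure. The closest known reaction type is the chiral N-triflylphosphoramide-catalysed [4+2] cycloaddition of aryl-substituted ortho-quinone methides with styrenes to 2,4-cis-2,4-diarylchromans; an enol ester of an arylacetaldehyde has not been used as the 2π partner. Ring C closes as a six-membered ring by cycloaddition across O1=C8a–C4a=C4, both new bonds forming on one face of the dienophile. C2 and C3 are set cis by the Z geometry of 7, C4 is set cis to both by the endo approach of ring B and the cis benzoyloxy group to the E-configured methide, and the absolute sense (2R,3R) by the face of 12 that the catalyst leaves open. The step needs C4 to bond to the benzoyloxy-bearing carbon and O1 to the benzylic carbon, which should be secured because the para-benzyloxy group of ring B stabilises positive charge at the benzylic carbon better than the acyl-attenuated enol oxygen does at the other. It also needs the quinone methide to form on ring A only, which is secured by the free O1–H while O7′ is benzylated and O8a′ silylated.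

Step 8
Reactants: 13 (2R,3R)-all-cis-7,8-bis(benzyloxy)-2-[3,4-bis(benzyloxy)phenyl]-4-[2,3-bis(benzyloxy)-5-formyl-4-(triisopropylsilyloxy)phenyl]chroman-3-yl benzoate; 6 1,2-bis(benzyloxy)-4-ethynylbenzene (3 equiv)
Product: 15 (2R,3R)-all-cis-7,8-bis(benzyloxy)-2-[3,4-bis(benzyloxy)phenyl]-4-[2,3-bis(benzyloxy)-5-{(1R)-3-[3,4-bis(benzyloxy)phenyl]-1-hydroxyprop-2-yn-1-yl}-4-(triisopropylsilyloxy)phenyl]chroman-3-yl benzoate, via methylzinc acetylide 14 (not isolated)
Conditions: Me2Zn (3 equiv), (R,R)-ProPhenol (20 mol %), Ph3PO (40 mol %), toluene, 0 to 4 °C; then H2O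
Reagents that add atoms: none
Why: Zinc–ProPhenol-catalysed enantioselective addition of the alkynylzinc to the aryl aldehyde (catalytic asymmetric alkynylation) forms C3′–C4′ and sets C4′ (1R in the propargylic alcohol) under catalyst control, the existing centres being remote and the benzoate inert to organozinc reagents.

Step 9
Reactants: 15 the (1R)-propargylic alcohol
Product: 16 (2R,3R)-all-cis-7,8-bis(benzyloxy)-2-[3,4-bis(benzyloxy)phenyl]-4-[2,3-bis(benzyloxy)-5-{(1R,2Z)-3-[3,4-bis(benzyloxy)phenyl]-1-hydroxyprop-2-en-1-yl}-4-(triisopropylsilyloxy)phenyl]chroman-3-yl benzoate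
Conditions: H2 (1 atm), Pd/CaCO3 poisoned with Pb(OAc)2 (Lindlar catalyst), quinoline, EtOAc, rt
Reagents that add atoms: none
Why: Lindlar semi-hydrogenation adds hydrogen syn to the alkyne and should stop at the (Z)-alkene, the basic quinoline-containing medium sparing the acid-labile diarylallyl alcohol, the benzyl ethers and the benzoate.

Step 10
Reactants: 16 the (1R,2Z)-allylic alcohol
Product: 17 (2R,3R)-all-cis-7,8-bis(benzyloxy)-2-[3,4-bis(benzyloxy)phenyl]-4-[2,3-bis(benzyloxy)-5-{(S)-[(2R,3S)-3-[3,4-bis(benzyloxy)phenyl]oxiran-2-yl](hydroxy)methyl}-4-(triisopropylsilyloxy)phenyl]chroman-3-yl benzoate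
Conditions: dimethyldioxirane (DMDO, 1.2 equiv), CH2Cl2/acetone, −40 to −20 °C
Reagents that add atoms: dimethyldioxirane, CC1(C)OO1
Why: Hydroxyl-directed epoxidation of a (Z)-allylic alcohol: 1,3-allylic strain holds H4′ in the plane of the alkene and the oxidant, hydrogen-bonded to the 4′-hydroxyl, is delivered to the face that carries it, which gives the threo epoxy alcohol (C3′ relayed from C4′) under neutral conditions that the electron-rich aryl oxirane should survive.

Step 11
Reactants: 17 the threo cis-epoxy alcohol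
Product: 19 (2R,3R)-all-cis-7,8-bis(benzyloxy)-2-[3,4-bis(benzyloxy)phenyl]-4-{(2R,3R,4S)-7,8-bis(benzyloxy)-2-[3,4-bis(benzyloxy)phenyl]-3,4-dihydroxychroman-6-yl}chroman-3-yl benzoate, via phenol 18 (not isolated)
Conditions: TBAF (1.1 equiv), AcOH (1.2 equiv), THF, 0 °C; then Ti(OiPr)4 (1.5 equiv), CH2Cl2, 0 °C to rt
Reagents that add atoms: none
Why: Fluoride frees O1′–H, which opens the titanium-activated oxirane at the benzylic carbon C2′ (C-3 of the 2,3-epoxy alcohol; 6-endo closure of ring F, preferred over 5-exo at C3′ because of benzylic activation) with inversion, so that the cis-oxirane gives the 2,3-cis relation and the threo relation becomes 3,4-trans (epoxide ring opening by a phenol).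

Step 12
Reactants: 19 the 3-benzoate of the protected dimer
Product: 20 (2R,3R,4S)-7,8-bis(benzyloxy)-6-{(2R,3R)-all-cis-7,8-bis(benzyloxy)-2-[3,4-bis(benzyloxy)phenyl]-3-hydroxychroman-4-yl}-2-[3,4-bis(benzyloxy)phenyl]chromane-3,4-diol
Conditions: NaOMe (0.3 equiv), MeOH/THF, rt to 40 °C
Reagents that add atoms: none
Why: Base-catalysed transesterification removes the benzoate while all phenols are still benzylated, so that the free polyphenol never meets base.

Step 13
Reactants: 20 the octabenzyl ether triol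
Product: 21 CNP0143773.1
Conditions: H2 (1 atm), Pd(OH)2/C, THF/MeOH, rt
Reagents that add atoms: none
Why: Neutral hydrogenolysis should cleave the eight benzyl ethers, C4′ carrying a free hydroxyl, the form of this benzylic position least prone to C–O hydrogenolysis.

Compound list
1 | 2,3,4-trihydroxybenzaldehyde | O=Cc1ccc(O)c(O)c1O | starting material
2 | 3,4-bis(benzyloxy)-2-hydroxybenzaldehyde | O=Cc1ccc(OCc2ccccc2)c(OCc2ccccc2)c1O | intermediate
3 | 3,4-bis(benzyloxy)-5-bromo-2-hydroxybenzaldehyde | O=Cc1cc(Br)c(OCc2ccccc2)c(OCc2ccccc2)c1O | intermediate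
4 | 3,4-bis(benzyloxy)-5-bromo-2-(triisopropylsilyloxy)benzaldehyde | O=Cc1cc(Br)c(OCc2ccccc2)c(OCc2ccccc2)c1O[Si](C(C)C)(C(C)C)C(C)C | intermediate
5 | 3,4-bis(benzyloxy)benzaldehyde | O=Cc1ccc(OCc2ccccc2)c(OCc2ccccc2)c1 | starting material
6 | 1,2-bis(benzyloxy)-4-ethynylbenzene | C#Cc1ccc(OCc2ccccc2)c(OCc2ccccc2)c1 | intermediate
7 | (Z)-2-[3,4-bis(benzyloxy)phenyl]ethenyl benzoate | O=C(O/C=C\c1ccc(OCc2ccccc2)c(OCc2ccccc2)c1)c1ccccc1 | intermediate
8 | lithium α-amino alkoxide of 4 with N,N,N′-trimethylethylenediamine (not isolated; carbinol carbon racemic) | [Li+].[O-]C(N(C)CCN(C)C)c1cc(Br)c(OCc2ccccc2)c(OCc2ccccc2)c1O[Si](C(C)C)(C(C)C)C(C)C | intermediate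
9 | 5-lithio analogue of 8 (aryllithium, not isolated) | [Li+].[O-]C(N(C)CCN(C)C)c1cc([Li])c(OCc2ccccc2)c(OCc2ccccc2)c1O[Si](C(C)C)(C(C)C)C(C)C | intermediate
10 | sodium 2,3-bis(benzyloxy)-6-formylphenolate (not isolated) | [Na+].[O-]c1c(C=O)ccc(OCc2ccccc2)c1OCc1ccccc1 | intermediate
11 | 3,4-bis(benzyloxy)-5-{[3,4-bis(benzyloxy)-2-hydroxyphenyl](hydroxy)methyl}-2-(triisopropylsilyloxy)benzaldehyde (both carbinol epimers) | O=Cc1cc(C(O)c2ccc(OCc3ccccc3)c(OCc3ccccc3)c2O)c(OCc2ccccc2)c(OCc2ccccc2)c1O[Si](C(C)C)(C(C)C)C(C)C | intermediate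
12 | (6E)-2,3-bis(benzyloxy)-6-{[2,3-bis(benzyloxy)-5-formyl-4-(triisopropylsilyloxy)phenyl]methylidene}cyclohexa-2,4-dien-1-one (ortho-quinone methide, not isolated) | O=C1/C(=C/c2cc(C=O)c(O[Si](C(C)C)(C(C)C)C(C)C)c(OCc3ccccc3)c2OCc2ccccc2)C=CC(OCc2ccccc2)=C1OCc1ccccc1 | intermediate
13 | (2R,3R)-all-cis-7,8-bis(benzyloxy)-2-[3,4-bis(benzyloxy)phenyl]-4-[2,3-bis(benzyloxy)-5-formyl-4-(triisopropylsilyloxy)phenyl]chroman-3-yl benzoate (2-aryl, 3-benzoyloxy and 4-aryl on one face) | C(c1ccccc1)Oc1ccc([C@H]2Oc3c(ccc(OCc4ccccc4)c3OCc3ccccc3)[C@@H](c3cc(C=O)c(O[Si](C(C)C)(C(C)C)C(C)C)c(OCc4ccccc4)c3OCc3ccccc3)[C@H]2OC(=O)c2ccccc2)cc1OCc1ccccc1 | intermediate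
14 | methyl{[3,4-bis(benzyloxy)phenyl]ethynyl}zinc (not isolated) | C[Zn]C#Cc1ccc(OCc2ccccc2)c(OCc2ccccc2)c1 | intermediate
15 | 13 with the formyl group replaced by (1R)-3-[3,4-bis(benzyloxy)phenyl]-1-hydroxyprop-2-yn-1-yl | C(c1ccccc1)Oc1ccc([C@H]2Oc3c(ccc(OCc4ccccc4)c3OCc3ccccc3)[C@@H](c3cc([C@H](O)C#Cc4ccc(OCc5ccccc5)c(OCc5ccccc5)c4)c(O[Si](C(C)C)(C(C)C)C(C)C)c(OCc4ccccc4)c3OCc3ccccc3)[C@H]2OC(=O)c2ccccc2)cc1OCc1ccccc1 | intermediate
16 | (1R,2Z)-allylic alcohol corresponding to 15 | C(c1ccccc1)Oc1ccc([C@H]2Oc3c(ccc(OCc4ccccc4)c3OCc3ccccc3)[C@@H](c3cc([C@H](O)/C=C\c4ccc(OCc5ccccc5)c(OCc5ccccc5)c4)c(O[Si](C(C)C)(C(C)C)C(C)C)c(OCc4ccccc4)c3OCc3ccccc3)[C@H]2OC(=O)c2ccccc2)cc1OCc1ccccc1 | intermediate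
17 | threo cis-epoxy alcohol: side chain (S)-[(2R,3S)-3-[3,4-bis(benzyloxy)phenyl]oxiran-2-yl](hydroxy)methyl | C(c1ccccc1)Oc1ccc([C@H]2Oc3c(ccc(OCc4ccccc4)c3OCc3ccccc3)[C@@H](c3cc([C@H](O)[C@H]4O[C@H]4c4ccc(OCc5ccccc5)c(OCc5ccccc5)c4)c(O[Si](C(C)C)(C(C)C)C(C)C)c(OCc4ccccc4)c3OCc3ccccc3)[C@H]2OC(=O)c2ccccc2)cc1OCc1ccccc1 | intermediate
18 | phenol from 17 by loss of the triisopropylsilyl group (not isolated) | C(c1ccccc1)Oc1ccc([C@H]2Oc3c(ccc(OCc4ccccc4)c3OCc3ccccc3)[C@@H](c3cc([C@H](O)[C@H]4O[C@H]4c4ccc(OCc5ccccc5)c(OCc5ccccc5)c4)c(O)c(OCc4ccccc4)c3OCc3ccccc3)[C@H]2OC(=O)c2ccccc2)cc1OCc1ccccc1 | intermediate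
19 | (2R,3R)-all-cis-7,8-bis(benzyloxy)-2-[3,4-bis(benzyloxy)phenyl]-4-{(2R,3R,4S)-7,8-bis(benzyloxy)-2-[3,4-bis(benzyloxy)phenyl]-3,4-dihydroxychroman-6-yl}chroman-3-yl benzoate | C(c1ccccc1)Oc1ccc([C@H]2Oc3c(ccc(OCc4ccccc4)c3OCc3ccccc3)[C@@H](c3cc4c(c(OCc5ccccc5)c3OCc3ccccc3)O[C@H](c3ccc(OCc5ccccc5)c(OCc5ccccc5)c3)[C@H](O)[C@H]4O)[C@H]2OC(=O)c2ccccc2)cc1OCc1ccccc1 | intermediate
20 | (2R,3R,4S)-7,8-bis(benzyloxy)-6-{(2R,3R)-all-cis-7,8-bis(benzyloxy)-2-[3,4-bis(benzyloxy)phenyl]-3-hydroxychroman-4-yl}-2-[3,4-bis(benzyloxy)phenyl]chromane-3,4-diol | C(c1ccccc1)Oc1ccc([C@H]2Oc3c(ccc(OCc4ccccc4)c3OCc3ccccc3)[C@@H](c3cc4c(c(OCc5ccccc5)c3OCc3ccccc3)O[C@H](c3ccc(OCc5ccccc5)c(OCc5ccccc5)c3)[C@H](O)[C@H]4O)[C@H]2O)cc1OCc1ccccc1 | intermediate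
21 | CNP0143773.1: all-cis (2R,3R) 7,8,3′,4′-tetrahydroxyflavan-3-ol unit bonded through C4 to C6′ of the (2R,3R,4S) 7,8,3′,4′-tetrahydroxyflavan-3,4-diol unit | Oc1ccc([C@H]2Oc3c(ccc(O)c3O)[C@@H](c3cc4c(c(O)c3O)O[C@H](c3ccc(O)c(O)c3)[C@H](O)[C@H]4O)[C@H]2O)cc1O | target

Total step count: 13. Longest linear sequence: 11 steps (steps 1, 2, 3, 6, 7, 8, 9, 10, 11, 12, 13).

Steps most likely to fail

Step 7 (Proposed new method). The enol ester may be too weak a 2π partner, so that the quinone methide is consumed by Friedel–Crafts attack on electron-rich rings or by self-addition; a stepwise path may lose the Z geometry, or an exo approach may give the C4 epimer. The fallback sets the three centres one after another by known reactions; it sets out from 11 and returns at 13. The quinone methide 12, generated as before, would be intercepted by diethyl (Z)-2-[3,4-bis(benzyloxy)phenyl]ethenylboronate F1 under catalysis by (S)-3,3′-dibromo-BINOL in toluene with 4 Å MS. F1 would come from 6 by trans-hydroboration with catecholborane, [Rh(cod)Cl]2, P(i-Pr)3 and Et3N, then exchange with ethanol. This biphenol-catalysed enantioselective conjugate alkenylation of ortho-quinone methides should give the (Z)-1,1,3-triarylpropene phenol F2 with C4 set as in 13 and the double bond intact. Silylation (TBSCl, imidazole) would give the silyl ether F3. Jacobsen–Katsuki epoxidation with [N,N′-bis(3,5-di-tert-butylsalicylidene)-trans-1,2-cyclohexanediamine]MnCl and NaOCl, which is at its best with cis-disubstituted aryl alkenes, would give the cis-oxirane F4; the enantiomeric series of the catalyst is chosen to place oxygen on the face that makes O3 cis to the C4 aryl group. TBAF followed by camphorsulfonic acid would close ring C by 6-endo attack of O1 at the benzylic C2 with inversion to the all-cis flavan-3-ol F5, and benzoylation (BzCl, pyridine, DMAP) would return to 13.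

Step 11. The oxirane may ionise at the benzylic carbon before the phenol arrives, which would lose the configuration at C2′, or it may be opened at C3′ in the 5-exo mode. The fallback closes ring F from a diol through an orthoester; it sets out from 16 and returns at 20. Hydroxyl-directed dihydroxylation (OsO4, TMEDA, CH2Cl2, −78 °C; the same face as in step 10, syn addition to the Z-alkene) would give the triol F8. TBAF/AcOH would free the phenol to give the tetraol F9. Triethyl orthoformate and PPTS would form the 2′,3′-orthoester, whose dioxolanylium ion is opened by O1′ at the benzylic C2′ with inversion (the orthoester cyclisation used for flavan-3-ols), to give the 3′-formate F10. NaOMe in MeOH would remove formate and benzoate together and return to 20.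

Step 8. The alkynylzinc may add sluggishly to the hindered ortho-silyloxy aldehyde or with poor face selectivity. The fallback sets C4′ by ketone reduction instead of C–C bond formation; it sets out from 13 and returns at 15. The lithium acetylide of 6 (n-BuLi, THF, −78 °C) would add to 13 to give the mixture of carbinol epimers F6, MnO2 would oxidise it to the ynone F7, and asymmetric transfer hydrogenation with RuCl(p-cymene)[(S,S)-TsDPEN] in HCO2H/Et3N would give 15.

Further compounds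
F1 | step 7 | diethyl (Z)-2-[3,4-bis(benzyloxy)phenyl]ethenylboronate | CCOB(OCC)/C=C\c1ccc(OCc2ccccc2)c(OCc2ccccc2)c1
F2 | step 7 | (Z)-1,1,3-triarylpropene phenol, C4 as in 13 | Oc1c(ccc(OCc2ccccc2)c1OCc1ccccc1)[C@@H](c1cc(C=O)c(O[Si](C(C)C)(C(C)C)C(C)C)c(OCc2ccccc2)c1OCc1ccccc1)/C=C\c1ccc(OCc2ccccc2)c(OCc2ccccc2)c1
F3 | step 7 | tert-butyldimethylsilyl ether of F2 | CC(C)(C)[Si](C)(C)Oc1c(ccc(OCc2ccccc2)c1OCc1ccccc1)[C@@H](c1cc(C=O)c(O[Si](C(C)C)(C(C)C)C(C)C)c(OCc2ccccc2)c1OCc1ccccc1)/C=C\c1ccc(OCc2ccccc2)c(OCc2ccccc2)c1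
F4 | step 7 | cis-oxirane of F3, oxygen on the face that becomes O3 | CC(C)(C)[Si](C)(C)Oc1c(ccc(OCc2ccccc2)c1OCc1ccccc1)[C@@H](c1cc(C=O)c(O[Si](C(C)C)(C(C)C)C(C)C)c(OCc2ccccc2)c1OCc1ccccc1)[C@H]1O[C@H]1c1ccc(OCc2ccccc2)c(OCc2ccccc2)c1
F5 | step 7 | (2R,3R)-all-cis-7,8-bis(benzyloxy)-2-[3,4-bis(benzyloxy)phenyl]-4-[2,3-bis(benzyloxy)-5-formyl-4-(triisopropylsilyloxy)phenyl]chroman-3-ol | C(c1ccccc1)Oc1ccc([C@H]2Oc3c(ccc(OCc4ccccc4)c3OCc3ccccc3)[C@@H](c3cc(C=O)c(O[Si](C(C)C)(C(C)C)C(C)C)c(OCc4ccccc4)c3OCc3ccccc3)[C@H]2O)cc1OCc1ccccc1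
F6 | step 8 | mixture of the C4′ epimers of 15 | C(c1ccccc1)Oc1ccc([C@H]2Oc3c(ccc(OCc4ccccc4)c3OCc3ccccc3)[C@@H](c3cc(C(O)C#Cc4ccc(OCc5ccccc5)c(OCc5ccccc5)c4)c(O[Si](C(C)C)(C(C)C)C(C)C)c(OCc4ccccc4)c3OCc3ccccc3)[C@H]2OC(=O)c2ccccc2)cc1OCc1ccccc1
F7 | step 8 | ynone: 13 with the formyl group replaced by 3-[3,4-bis(benzyloxy)phenyl]prop-2-ynoyl | C(c1ccccc1)Oc1ccc([C@H]2Oc3c(ccc(OCc4ccccc4)c3OCc3ccccc3)[C@@H](c3cc(C(=O)C#Cc4ccc(OCc5ccccc5)c(OCc5ccccc5)c4)c(O[Si](C(C)C)(C(C)C)C(C)C)c(OCc4ccccc4)c3OCc3ccccc3)[C@H]2OC(=O)c2ccccc2)cc1OCc1ccccc1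
F8 | step 11 | triol from 16: 2′,3′-erythro, 3′,4′-threo 1,3-diarylpropane-1,2,3-triol side chain, silyl ether intact | C(c1ccccc1)Oc1ccc([C@H]2Oc3c(ccc(OCc4ccccc4)c3OCc3ccccc3)[C@@H](c3cc([C@H](O)[C@@H](O)[C@@H](O)c4ccc(OCc5ccccc5)c(OCc5ccccc5)c4)c(O[Si](C(C)C)(C(C)C)C(C)C)c(OCc4ccccc4)c3OCc3ccccc3)[C@H]2OC(=O)c2ccccc2)cc1OCc1ccccc1
F9 | step 11 | phenol from F8 by loss of the triisopropylsilyl group | C(c1ccccc1)Oc1ccc([C@H]2Oc3c(ccc(OCc4ccccc4)c3OCc3ccccc3)[C@@H](c3cc([C@H](O)[C@@H](O)[C@@H](O)c4ccc(OCc5ccccc5)c(OCc5ccccc5)c4)c(O)c(OCc4ccccc4)c3OCc3ccccc3)[C@H]2OC(=O)c2ccccc2)cc1OCc1ccccc1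
F10 | step 11 | 3′-O-formate of 19 | C(c1ccccc1)Oc1ccc([C@H]2Oc3c(ccc(OCc4ccccc4)c3OCc3ccccc3)[C@@H](c3cc4c(c(OCc5ccccc5)c3OCc3ccccc3)O[C@H](c3ccc(OCc5ccccc5)c(OCc5ccccc5)c3)[C@H](OC=O)[C@H]4O)[C@H]2OC(=O)c2ccccc2)cc1OCc1ccccc1
A1 | direct plan | (2R,3S)-7,8-bis(benzyloxy)-2-[3,4-bis(benzyloxy)phenyl]chroman-3-ol (2,3-trans) | O[C@H]1Cc2ccc(OCc3ccccc3)c(OCc3ccccc3)c2O[C@@H]1c1ccc(OCc2ccccc2)c(OCc2ccccc2)c1
A2 | direct plan | (2R)-2,3-trans-3,4-trans-4-(benzylsulfanyl)-7,8-bis(benzyloxy)-2-[3,4-bis(benzyloxy)phenyl]chroman-3-ol | C(c1ccccc1)Oc1ccc([C@H]2Oc3c(ccc(OCc4ccccc4)c3OCc3ccccc3)[C@@H](SCc3ccccc3)[C@@H]2O)cc1OCc1ccccc1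
A3 | direct plan | (2R,3S,4S)-7,8-bis(benzyloxy)-2-[3,4-bis(benzyloxy)phenyl]chromane-3,4-diyl dibenzyl dicarbonate | c1cc2c(c(OCc3ccccc3)c1OCc1ccccc1)O[C@H](c1ccc(OCc3ccccc3)c(OCc3ccccc3)c1)[C@H](OC(=O)OCc1ccccc1)[C@H]2OC(=O)OCc1ccccc1
A4 | direct plan | C4→C6′ dimer with 2,3-trans-3,4-trans upper unit (free 3-OH) and lower unit as in A3 | C(c1ccccc1)Oc1ccc([C@H]2Oc3c(ccc(OCc4ccccc4)c3OCc3ccccc3)[C@@H](c3cc4c(c(OCc5ccccc5)c3OCc3ccccc3)O[C@H](c3ccc(OCc5ccccc5)c(OCc5ccccc5)c3)[C@H](OC(=O)OCc3ccccc3)[C@H]4OC(=O)OCc3ccccc3)[C@@H]2O)cc1OCc1ccccc1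
A5 | direct plan | C4→C6′ dimer with (2R)-2,4-cis-chroman-3-one upper unit | C(c1ccccc1)Oc1ccc([C@H]2Oc3c(ccc(OCc4ccccc4)c3OCc3ccccc3)[C@@H](c3cc4c(c(OCc5ccccc5)c3OCc3ccccc3)O[C@H](c3ccc(OCc5ccccc5)c(OCc5ccccc5)c3)[C@H](OC(=O)OCc3ccccc3)[C@H]4OC(=O)OCc3ccccc3)C2=O)cc1OCc1ccccc1
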